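**Strategy.** The quinone is traced back to hydroquinone 14, whose carbocycle is grown from a cyclobutenone by a two-carbon ring expansion (Moore rearrangement). The precursor, 4-alkenyl-4-hydroxy-3-methoxycyclobutenone 11, comes from 1,2-addition of a pentacosenyllithium to methyl semisquarate. On heating, the four-membered ring opens to a dienylketene that closes by 6π electrocyclisation. The step exploits the para relationship of the oxygens on C1 and C4 of the quinone ring: the ketene carbon becomes C1, the carbinol carbon C4, the cyclobutenone alkene supplies C6–H and C5–OMe, and the side-arm alkene supplies C3 (docosyl) and C2 (methyl), the new bond being C1–C2. Oxidation in the same flask gives the quinone.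

Key step: step 5

Remark on the chemistry: ring numbering follows the name 3-docosyl-5-methoxy-2-methylcyclohexa-2,5-diene-1,4-dione. The target has no stereocentre. The alkene geometry of 9 to 12 and the racemic centres of 2, 11 and 13 do not reach the product; the geometry expected from step 3 is drawn.

**Route**

Step 1
Reactants: 1 dimethyl squarate (3,4-dimethoxycyclobut-3-ene-1,2-dione)
Product: 3 methyl semisquarate (3-methoxycyclobut-3-ene-1,2-dione), via hydroxycyclobutenone 2 (not isolated)
Conditions: LiAlH(OtBu)3 (1.05 equiv), THF, −78 to −20 °C; then 6 M HCl, CH2Cl2, 0 °C to rt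
Reagents that add atoms: water, O
Why: The hindered hydride adds 1,2 to one of the two equivalent carbonyls, and in acid the carbinol ionises to a methoxy-stabilised cyclobutenyl cation that water captures at the vinylogous carbon with loss of methanol (reduction followed by acid-mediated 1,3-carbonyl transposition, the standard semisquarate preparation).

Step 2
Reactants: 4 acetaldehyde; 5 carbon tetrabromide
Product: 6 1,1-dibromoprop-1-ene
Conditions: PPh3, CH2Cl2, 0 °C; pentane trituration, distillation
Reagents that add atoms: none
Why: The ylide Ph3P=CBr2 formed from CBr4 and PPh3 olefinates the aldehyde in a Wittig reaction (Ramirez gem-dibromoolefination, first stage of the Corey–Fuchs sequence).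

Step 3
Reactants: 7 1-bromodocosane; 6 1,1-dibromoprop-1-ene
Product: 9 (Z)-3-bromopentacos-2-ene, via docosylzinc bromide 8 (not isolated)
Conditions: 7, Zn dust, I2 (5 mol %), DMA, 80 °C; then 6 (excess), PdCl2(DPEphos) (3 mol %), THF, 0 °C to rt
Reagents that add atoms: none
Why: In this Negishi coupling zinc inserts into the primary C–Br bond and zerovalent palladium adds to the less hindered C–Br bond trans to the methyl group, so one docosyl group is delivered and the hindered bromide that remains is (Z); either geometry would serve, because both bromines sit on the same carbon and the geometry is lost in step 5.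

Step 4
Reactants: 9 (Z)-3-bromopentacos-2-ene; 3 methyl semisquarate
Product: 11 4-hydroxy-3-methoxy-4-[(2Z)-pentacos-2-en-3-yl]cyclobut-2-en-1-one (racemic), via alkenyllithium 10 (not isolated)
Conditions: 9, t-BuLi (2.0 equiv), THF/Et2O, −78 °C; then 3, THF, −78 °C; aq. NH4Cl, −78 °C
Reagents that add atoms: none
Why: Bromine–lithium exchange with retention gives alkenyllithium 10, which adds 1,2 to the ketone-like carbonyl next to the C–OMe carbon of 3 because the other carbonyl is deactivated as a vinylogous ester; the carbinol centre forms racemic and is erased in step 5.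

Step 5
Reactants: 11 4-hydroxy-3-methoxy-4-[(2Z)-pentacos-2-en-3-yl]cyclobut-2-en-1-one
Product: 15 3-docosyl-5-methoxy-2-methylcyclohexa-2,5-diene-1,4-dione (target), via dienylketene 12 (not isolated), via cyclohexadienone 13 (not isolated), via hydroquinone 14 (not isolated)
Conditions: p-xylene (degassed), 138 °C, Ar; then Ag2O, Na2SO4, Et2O, rt
Reagents that add atoms: none
Why: Heating breaks the C1–C4 bond of the cyclobutenone in a conrotatory four-electron electrocyclic opening to dienylketene 12, whose ketene carbon then bonds to the CH(CH3) terminus in a disrotatory six-electron electrocyclisation to give dienone 13; enolisation aromatises it to hydroquinone 14, which Ag2O dehydrogenates to quinone 15. The closest known reaction type is the Moore rearrangement of 4-alkenyl-4-hydroxycyclobutenones to hydroquinones. The six-membered carbocycle is closed by a 6π electrocyclic ring closure that forms the C1–C2 bond of the quinone, so the four-membered ring is enlarged by the two alkene carbons of the side arm. No lasting stereocentre is created: the carbinol centre of 11 and the transient CH(CH3) centre of 13 both become sp2, and the alkene geometry is lost. The step needs torquoselectivity in the ring opening, with the alkenyl arm turning inward toward the ketene, and this is secured by the donor hydroxyl on the same carbon, which rotates outward; regiochemistry needs no control because each substituent is already bonded to its ring carbon in 11. Oxygen is excluded during heating so that the electron-rich hydroquinone is oxidised only in the controlled second stage.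

**Compound list**

1 | dimethyl squarate (3,4-dimethoxycyclobut-3-ene-1,2-dione) | COC1=C(OC)C(=O)C1=O | starting material
2 | 4-hydroxy-2,3-dimethoxycyclobut-2-en-1-one (racemic) | COC1=C(OC)C(O)C1=O | intermediate
3 | methyl semisquarate (3-methoxycyclobut-3-ene-1,2-dione) | COC1=CC(=O)C1=O | intermediate
4 | acetaldehyde | CC=O | starting material
5 | carbon tetrabromide | BrC(Br)(Br)Br | starting material
6 | 1,1-dibromoprop-1-ene | CC=C(Br)Br | intermediate
7 | 1-bromodocosane | CCCCCCCCCCCCCCCCCCCCCCBr | starting material
8 | docosylzinc bromide | CCCCCCCCCCCCCCCCCCCCCC[Zn]Br | intermediate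
9 | (Z)-3-bromopentacos-2-ene | C/C=C(\Br)CCCCCCCCCCCCCCCCCCCCCC | intermediate
10 | (E)-pentacos-2-en-3-yllithium (lithium cis to the methyl group) | C/C=C(\[Li])CCCCCCCCCCCCCCCCCCCCCC | intermediate
11 | 4-hydroxy-3-methoxy-4-[(2Z)-pentacos-2-en-3-yl]cyclobut-2-en-1-one (racemic) | C/C=C(\C1(O)C(OC)=CC1=O)CCCCCCCCCCCCCCCCCCCCCC | intermediate
12 | (3Z,5Z)-5-docosyl-4-hydroxy-3-methoxyhepta-1,3,5-trien-1-one (dienylketene) | O=C=C/C(OC)=C(O)\C(CCCCCCCCCCCCCCCCCCCCCC)=C/C | intermediate
13 | 5-docosyl-4-hydroxy-3-methoxy-6-methylcyclohexa-2,4-dien-1-one (racemic) | CC1C(=O)C=C(OC)C(O)=C1CCCCCCCCCCCCCCCCCCCCCC | intermediate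
14 | 3-docosyl-5-methoxy-2-methylbenzene-1,4-diol (hydroquinone) | CCCCCCCCCCCCCCCCCCCCCCc1c(C)c(O)cc(OC)c1O | intermediate
15 | 3-docosyl-5-methoxy-2-methylcyclohexa-2,5-diene-1,4-dione | CCCCCCCCCCCCCCCCCCCCCCC1=C(C)C(=O)C=C(OC)C1=O | target

**Step count.** Total: 5 steps. Longest linear sequence: 4 steps (4 → 6 → 9 → 11 → 15).

**Steps most likely to fail**

1. Step 5 (key step). The hydroxyl may rotate inward during ring opening and then add to the ketene, giving a butenolide instead of the arene. Closure onto the methyl-bearing alkene terminus may be slow enough for the ketene to be lost to oligomerisation. The free hydroquinone may also degrade by uncontrolled oxidation during heating. The fallback sets out from 11 and masks the carbinol. Silylation of 11 (Me3SiCl, imidazole, DMF, 0 °C) should give 3-methoxy-4-[(2Z)-pentacos-2-en-3-yl]-4-(trimethylsilyloxy)cyclobut-2-en-1-one F1. Thermolysis of this ether in p-xylene at 138 °C, where lactonisation is impossible, should give 3-docosyl-5-methoxy-2-methyl-4-(trimethylsilyloxy)phenol F2. Oxidative desilylation with (NH4)2Ce(NO3)6 in MeCN/H2O at 0 °C returns to the route at 15.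

2. Step 4. The alkenyllithium may add in conjugate fashion to the unsubstituted CH carbon of 3 or attack the vinylogous ester carbonyl. The labile adduct may also be lost by retro-addition or acid-promoted rearrangement during work-up and chromatography. The fallback sets out from 10 and avoids 3 and 11 altogether by a Danheiser benzannulation, again a four-to-six ring expansion.
   - Carboxylation of 10 (CO2, THF, −78 °C) should give (Z)-2-docosylbut-2-enoic acid F3.
   - (COCl)2 with catalytic DMF in CH2Cl2 should give (Z)-2-docosylbut-2-enoyl chloride F4.
   - Me3SiCHN2 and Et3N in MeCN/THF at 0 °C should give (Z)-1-diazo-3-docosylpent-3-en-2-one F5.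
   - Irradiation of F5 at 254 nm in CH2Cl2 with excess methoxyacetylene should trigger a photochemical Wolff rearrangement to (Z)-3-docosylpenta-1,3-dien-1-one F6. This vinylketene should add to the ynol ether in a regioselective [2+2] cycloaddition to give 3-methoxy-4-[(2Z)-pentacos-2-en-3-yl]cyclobut-2-en-1-one F7.
   - On warming to 80 °C, F7 should open and reclose by six-electron electrocyclisation to 3-docosyl-5-methoxy-2-methylphenol F8.
   - Oxidation of F8 at the free para position with (KSO3)2NO in aqueous acetone buffered with KH2PO4 returns to the route at 15.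

3. Step 3. A second alkylation of the product bromide may compete, the alkylpalladium intermediate may undergo β-hydride elimination, and zinc insertion into the waxy bromide may stall. The fallback sets out from 6 and takes the docosyl group from boron instead of zinc. Hydroboration of commercial docos-1-ene with 9-BBN-H in THF should give B-docosyl-9-borabicyclo[3.3.1]nonane F9. A B-alkyl Suzuki–Miyaura coupling with 6 (PdCl2(dppf), K3PO4, THF/DMF/H2O, rt), again at the C–Br bond trans to the methyl group, returns to the route at 9.

**Further compounds**

F1 | step 5 | 3-methoxy-4-[(2Z)-pentacos-2-en-3-yl]-4-(trimethylsilyloxy)cyclobut-2-en-1-one (racemic) | C/C=C(\C1(O[Si](C)(C)C)C(OC)=CC1=O)CCCCCCCCCCCCCCCCCCCCCC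
F2 | step 5 | 3-docosyl-5-methoxy-2-methyl-4-(trimethylsilyloxy)phenol | CCCCCCCCCCCCCCCCCCCCCCc1c(C)c(O)cc(OC)c1O[Si](C)(C)C
F3 | step 4 | (Z)-2-docosylbut-2-enoic acid | C/C=C(\C(=O)O)CCCCCCCCCCCCCCCCCCCCCC
F4 | step 4 | (Z)-2-docosylbut-2-enoyl chloride | C/C=C(\C(=O)Cl)CCCCCCCCCCCCCCCCCCCCCC
F5 | step 4 | (Z)-1-diazo-3-docosylpent-3-en-2-one | C/C=C(\C(=O)C=[N+]=[N-])CCCCCCCCCCCCCCCCCCCCCC
F6 | step 4 | (Z)-3-docosylpenta-1,3-dien-1-one (vinylketene) | C/C=C(\C=C=O)CCCCCCCCCCCCCCCCCCCCCC
F7 | step 4 | 3-methoxy-4-[(2Z)-pentacos-2-en-3-yl]cyclobut-2-en-1-one (racemic) | C/C=C(\C1C(OC)=CC1=O)CCCCCCCCCCCCCCCCCCCCCC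
F8 | step 4 | 3-docosyl-5-methoxy-2-methylphenol | CCCCCCCCCCCCCCCCCCCCCCc1cc(OC)cc(O)c1C
F9 | step 3 | B-docosyl-9-borabicyclo[3.3.1]nonane | CCCCCCCCCCCCCCCCCCCCCCB1C2CCCC1CCC2
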